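The trap in repeating this run is to read falling [D] as G appearing: at 12.0 min the alpha run, charged at 1.5 M, had lost 92.5 % of its D, yet G read 28.9 %.

| flask | D | remark | time |
|---|---|---|---|
| alpha | 1.5 M | run made earlier |  |
| flask | 3.0 M |  | 12 min |

alpha run (percent of the D charged)

| time / min | G / % | D / % |
|---|---|---|
| 3.00 | 13.6 | 49.5 |
| 4.00 | 18.1 | 38.0 |
| 5.00 | 19.1 | 31.8 |
| 6.00 | 20.8 | 26.3 |
| 10.0 | 26.4 | 8.2 |
| 12.0 | 28.9 | 7.5 |

(readings scatter by 1 percentage point)

* time up to 12 min at which G stands highest
* the amount of G, in percent of the D charged, at that time



So I divided G by D lost, and time dropped out. Summed over the alpha readings this gave 0.289, and I carried this share of lost D that appears as G, the selectivity. Single readings gave 0.269 at 3.00 min and 0.312 at 12.0 min, while the D reading went from 49.5 % to 7.5 %. In the alpha run D kept 0.531 of itself from 3.00 min to 6.00 min and 0.285 over a span twice as long, which reads as first order, so I let the 3.0 M flask follow it in percent.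

From above, with the whole charge lost, G came to 28.9 %. From below, with the loss read at 10.0 min, it came to 26.6 %. With the loss read at 12.0 min I committed to 26.8 %, at the end of the window, since G read more at 12.0 min than at 10.0 min.

The forecast said 27.5 % (23.5 % to 30 %) at 12 min (10.5 min to 12 min), higher than my figure but inside my bracket, calling G “a parallel product of fixed share”.

The flask gave G 27.9 % at 12.0 min, also inside the bracket.

    E ⇌ X (K = 0.360, k = 0.0150 min⁻¹)
    D → L (k = 0.160 min⁻¹)
    L → Q (k = 0.0580 min⁻¹)
    D → G (k = 0.0680 min⁻¹)
    Q ⇌ E (K = 0.730, k = 0.0230 min⁻¹)

In the flask the passing of D into L and the passing of D into G are both first order in D, so their rates stood at 2.35 to one at every moment and G took 0.298 of the D lost. With 6.5 % of D left in the flask, the carried share asks for 27.0 % of G, against the 27.9 % it held. In the neighbour flask read at 5.0 min, D stood at 32.0 %, so the carried share asks for 19.7 % of G, and that flask held 20.3 %.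

All runs are simulated with constants of no real substance.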